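**Retrosynthetic overview**
1. Target 16 ⇐ 13: the ring B phenol is unmasked from an aryl aldehyde (Baeyer–Villiger) and the methyl ester is saponified in the same final operation.
2. 13 ⇐ 10 + 12: the diaryl ether C–O bond comes from SNAr on a 2-fluorobenzoate.
3. 10 ⇐ 7: the carboxyl carbon is introduced by ortho-lithiation between F and OMe.
4. 7 ⇐ 2 + 3 (key C–C bond): the carbinol carbon of 3-methylbutanal is used as a carbanion (sparteine-lithiated isoamyl carbamate) and joined to the aryl bromide carbon by Negishi coupling, which sets the (S) centre directly.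
5. No ring is formed; both benzene rings are bought (3 for ring A, 11 for ring B).

Assumption: the stereodescriptor in the SMILES is read as (S) at the benzylic carbinol carbon (O > aryl > CH2 > H), and that enantiomer is made.

**Step 1**
Reactants: 1 3-methylbutan-1-ol
Product: 2 3-methylbutyl N,N-diisopropylcarbamate
Conditions: NaH, iPr2NCOCl, THF, 0 °C → reflux
Reagents that add atoms: N,N-diisopropylcarbamoyl chloride, CC(C)N(C(C)C)C(Cl)=O
Why: Carbamoylation (nucleophilic acyl substitution) of the sodium alkoxide installs the hindered carbamate that directs and stabilises α-lithiation.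

**Step 2**
Reactants: 2 3-methylbutyl N,N-diisopropylcarbamate; 3 1-bromo-4-fluoro-2-methoxybenzene
Product: 6 (S)-1-(4-fluoro-2-methoxyphenyl)-3-methylbutyl N,N-diisopropylcarbamate, via α-lithio carbamate 4 (not isolated), via α-zincio carbamate 5 (not isolated)
Conditions: 2 (1.4 equiv), sBuLi (1.3 equiv), (+)-sparteine (1.3 equiv), Et2O, −78 °C, 5 h; ZnCl2 (THF), −78 °C → rt; then 3 (1.0 equiv), Pd(OAc)2 (5 mol %), tBu3P·HBF4 (10 mol %), toluene, rt → 40 °C
Reagents that add atoms: none
Why: Hoppe asymmetric deprotonation with sBuLi/(+)-sparteine removes the pro-R α-proton to give the configurationally stable (R)-α-oxyalkyllithium 4 (the aldehyde carbonyl carbon acting as a nucleophile), which transmetalates to zinc and undergoes Negishi cross-coupling with the electrophilic aryl carbon of 3 with retention throughout, setting the (S)-benzylic centre.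

**Step 3**
Reactants: 6 (S)-1-(4-fluoro-2-methoxyphenyl)-3-methylbutyl N,N-diisopropylcarbamate
Product: 7 (S)-1-(4-fluoro-2-methoxyphenyl)-3-methylbutan-1-ol
Conditions: LiAlH4, THF, reflux; H2O/NaOH work-up
Reagents that add atoms: none
Why: Reductive carbamate cleavage by hydride attack at the carbonyl carbon breaks no bond to the stereocentre, so the (S) configuration is retained.

**Step 4**
Reactants: 7 (S)-1-(4-fluoro-2-methoxyphenyl)-3-methylbutan-1-ol
Product: 10 methyl 6-fluoro-3-[(1S)-1-hydroxy-3-methylbutyl]-2-methoxybenzoate, via aryllithium alkoxide 8 (not isolated), via carbonate ester 9 (not isolated)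
Conditions: nBuLi (2.3 equiv), THF, −78 °C; cannulate into ClCO2Me (3 equiv), −78 → 0 °C; then K2CO3 (cat.), MeOH, rt
Reagents that add atoms: methyl chloroformate, COC(Cl)=O
Why: Directed ortho-metalation: after O-deprotonation the second equivalent of nBuLi removes the most acidic ring proton (flanked by F and OMe), both lithium sites are acylated, and the unhindered alkyl methyl carbonate is then methanolysed selectively while the di-ortho-substituted aryl ester survives.

**Step 5**
Reactants: 11 2,6-bis(hydroxymethyl)-4-methylphenol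
Product: 12 2-hydroxy-3-(hydroxymethyl)-5-methylbenzaldehyde
Conditions: activated MnO2 (5 equiv), CHCl3, rt, stopped at mono-oxidation
Reagents that add atoms: none
Why: Selective benzylic oxidation by MnO2; the first aldehyde is hydrogen-bonded to the phenol and deactivates the ring, so the second hydroxymethyl group reacts much more slowly.

**Step 6**
Reactants: 10 methyl 6-fluoro-3-[(1S)-1-hydroxy-3-methylbutyl]-2-methoxybenzoate; 12 2-hydroxy-3-(hydroxymethyl)-5-methylbenzaldehyde
Product: 13 methyl 6-[2-formyl-6-(hydroxymethyl)-4-methylphenoxy]-3-[(1S)-1-hydroxy-3-methylbutyl]-2-methoxybenzoate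
Conditions: Cs2CO3, DMSO, 100 °C
Reagents that add atoms: none
Why: Nucleophilic aromatic substitution (addition–elimination): the caesium phenoxide of 12 displaces fluoride ortho to the ester, while the much less acidic aliphatic hydroxyls stay protonated and do not compete.

**Step 7**
Reactants: 13 methyl 6-[2-formyl-6-(hydroxymethyl)-4-methylphenoxy]-3-[(1S)-1-hydroxy-3-methylbutyl]-2-methoxybenzoate
Product: 16 6-[2-hydroxy-6-(hydroxymethyl)-4-methylphenoxy]-3-[(1S)-1-hydroxy-3-methylbutyl]-2-methoxybenzoic acid (CNP0221397.1), via aryl formate 14 (not isolated), via phenol methyl ester 15 (not isolated)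
Conditions: mCPBA, CH2Cl2, 0 °C → rt; Na2S2O3 quench, evaporate; KOH, MeOH–H2O, 65 °C, N2; cold 1 M HCl to pH 3
Reagents that add atoms: mCPBA (3-chloroperoxybenzoic acid), O=C(OO)c1cccc(Cl)c1; potassium hydroxide (its oxygen ends in the CO2H group), [K+].[OH-]
Why: Baeyer–Villiger (Dakin-type) oxidation, in which the aryl group bearing the ortho aryloxy donor migrates to give formate 14, followed by saponification of the formate and the methyl ester; the stereocentre is not touched.

**Compound list**
1 | 3-methylbutan-1-ol | CC(C)CCO | starting material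
2 | 3-methylbutyl N,N-diisopropylcarbamate | CC(C)CCOC(=O)N(C(C)C)C(C)C | intermediate
3 | 1-bromo-4-fluoro-2-methoxybenzene (2-bromo-5-fluoroanisole) | COc1cc(F)ccc1Br | starting material
4 | (R)-1-lithio-3-methylbutyl N,N-diisopropylcarbamate, as its (+)-sparteine complex | [Li][C@@H](OC(=O)N(C(C)C)C(C)C)CC(C)C | intermediate
5 | (R)-[1-(diisopropylcarbamoyloxy)-3-methylbutyl]zinc chloride | Cl[Zn][C@@H](OC(=O)N(C(C)C)C(C)C)CC(C)C | intermediate
6 | (S)-1-(4-fluoro-2-methoxyphenyl)-3-methylbutyl N,N-diisopropylcarbamate | COc1cc(F)ccc1[C@@H](OC(=O)N(C(C)C)C(C)C)CC(C)C | intermediate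
7 | (S)-1-(4-fluoro-2-methoxyphenyl)-3-methylbutan-1-ol | COc1cc(F)ccc1[C@@H](O)CC(C)C | intermediate
8 | lithium (S)-1-(4-fluoro-3-lithio-2-methoxyphenyl)-3-methylbutan-1-olate | COc1c([C@@H](O[Li])CC(C)C)ccc(F)c1[Li] | intermediate
9 | methyl 6-fluoro-2-methoxy-3-[(1S)-1-(methoxycarbonyloxy)-3-methylbutyl]benzoate | COC(=O)c1c(F)ccc([C@@H](OC(=O)OC)CC(C)C)c1OC | intermediate
10 | methyl 6-fluoro-3-[(1S)-1-hydroxy-3-methylbutyl]-2-methoxybenzoate | COC(=O)c1c(F)ccc([C@@H](O)CC(C)C)c1OC | intermediate
11 | 2,6-bis(hydroxymethyl)-4-methylphenol | Cc1cc(CO)c(O)c(CO)c1 | starting material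
12 | 2-hydroxy-3-(hydroxymethyl)-5-methylbenzaldehyde | Cc1cc(CO)c(O)c(C=O)c1 | intermediate
13 | methyl 6-[2-formyl-6-(hydroxymethyl)-4-methylphenoxy]-3-[(1S)-1-hydroxy-3-methylbutyl]-2-methoxybenzoate | COC(=O)c1c(Oc2c(C=O)cc(C)cc2CO)ccc([C@@H](O)CC(C)C)c1OC | intermediate
14 | methyl 6-[2-(formyloxy)-6-(hydroxymethyl)-4-methylphenoxy]-3-[(1S)-1-hydroxy-3-methylbutyl]-2-methoxybenzoate | COC(=O)c1c(Oc2c(OC=O)cc(C)cc2CO)ccc([C@@H](O)CC(C)C)c1OC | intermediate
15 | methyl 6-[2-hydroxy-6-(hydroxymethyl)-4-methylphenoxy]-3-[(1S)-1-hydroxy-3-methylbutyl]-2-methoxybenzoate | COC(=O)c1c(Oc2c(O)cc(C)cc2CO)ccc([C@@H](O)CC(C)C)c1OC | intermediate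
16 | 6-[2-hydroxy-6-(hydroxymethyl)-4-methylphenoxy]-3-[(1S)-1-hydroxy-3-methylbutyl]-2-methoxybenzoic acid | COc1c([C@@H](O)CC(C)C)ccc(Oc2c(O)cc(C)cc2CO)c1C(=O)O | target

**Step count and risks**
Total steps: 7. Longest linear sequence: 6 (steps 1, 2, 3, 4, 6, 7); step 5 is a one-step side branch.

Most likely to fail, step 6 (SNAr). The fluoride is activated only by a twisted ortho ester, and the phenoxide of 12 is hindered and deactivated by its aldehyde. The fallback sets out from 10 and 11 and comes back at 13. Couple 10 with the aldehyde-free, more nucleophilic phenoxide of 11 (Cs2CO3, DMSO, 100 °C) to give methyl 6-[2,6-bis(hydroxymethyl)-4-methylphenoxy]-3-[(1S)-1-hydroxy-3-methylbutyl]-2-methoxybenzoate F12. Then desymmetrise by primary-selective mono-oxidation (TEMPO cat., PhI(OAc)2 1 equiv, CH2Cl2, run to partial conversion, diol recycled) to reach 13. This moves the oxidation of step 5 to after the ether bond is made.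

Second, step 2 (asymmetric lithiation, zinc transmetalation, Negishi coupling). Risks are incomplete coupling at the ortho-methoxy bromide, β-hydride side reactions at palladium, or eroded er. The fallback sets out from 3 and comes back at 7, using an acyl anion equivalent and a catalyst-controlled reduction.
- Condense 3-methylbutanal with tert-butylhydrazine to give 3-methylbutanal N-tert-butylhydrazone F1.
- C-arylate it with 3 (Pd2(dba)3, bisphosphine, NaOtBu, toluene, 80 °C) to give 1-(tert-butyldiazenyl)-1-(4-fluoro-2-methoxyphenyl)-3-methylbutane F2, which tautomerises to 1-(4-fluoro-2-methoxyphenyl)-3-methylbutan-1-one N-tert-butylhydrazone F3.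
- Hydrolyse with aqueous acid to 1-(4-fluoro-2-methoxyphenyl)-3-methylbutan-1-one F4.
- Reduce with BH3·SMe2 and (R)-2-methyl-CBS-oxazaborolidine to give the (S)-alcohol 7, replacing steps 2 and 3.

Third, step 4 (ring lithiation of a lithium alkoxide, double acylation). Risks are wrong-site metalation, LiF loss to an aryne, or ketone formation. The fallback sets out from 3 and 1 and comes back at 10; it installs the ester before the key coupling and uses an acid/base-cleavable carbamate.
- Deprotonate 3 with LDA (THF, −78 °C) to (3-bromo-6-fluoro-2-methoxyphenyl)lithium F5 and trap with ClCO2Me to give methyl 3-bromo-6-fluoro-2-methoxybenzoate F6.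
- Carbamoylate 1 with 2,2,4,4-tetramethyl-1,3-oxazolidine-3-carbonyl chloride (NaH, THF) to give 3-methylbutyl 2,2,4,4-tetramethyl-1,3-oxazolidine-3-carboxylate F7.
- Treat F7 as in step 2 to pass through (R)-1-lithio-3-methylbutyl 2,2,4,4-tetramethyl-1,3-oxazolidine-3-carboxylate F8 and the derived (R)-alkylzinc chloride F9, and couple with F6 under the same Pd(OAc)2/tBu3P·HBF4 conditions. This gives methyl 6-fluoro-2-methoxy-3-[(1S)-3-methyl-1-(2,2,4,4-tetramethyl-1,3-oxazolidine-3-carbonyloxy)butyl]benzoate F10.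
- MeSO3H in MeOH at reflux opens the N,O-acetal to methyl 6-fluoro-3-[(1S)-1-{[(1-hydroxy-2-methylpropan-2-yl)carbamoyl]oxy}-3-methylbutyl]-2-methoxybenzoate F11. The arene is electron-poor at this stage, so the benzylic C–O bond does not ionise.
- K2CO3 in MeOH then releases 10 by cyclisation of the hydroxy carbamate. This replaces steps 1 to 4 and needs neither LiAlH4 nor the aryllithium alkoxide.

**Further compounds**
F1 | step 2 | 3-methylbutanal N-tert-butylhydrazone | CC(C)CC=NNC(C)(C)C
F2 | step 2 | 1-(tert-butyldiazenyl)-1-(4-fluoro-2-methoxyphenyl)-3-methylbutane (racemic) | COc1cc(F)ccc1C(CC(C)C)N=NC(C)(C)C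
F3 | step 2 | 1-(4-fluoro-2-methoxyphenyl)-3-methylbutan-1-one N-tert-butylhydrazone | COc1cc(F)ccc1C(CC(C)C)=NNC(C)(C)C
F4 | step 2 | 1-(4-fluoro-2-methoxyphenyl)-3-methylbutan-1-one | COc1cc(F)ccc1C(=O)CC(C)C
F5 | step 4 | (3-bromo-6-fluoro-2-methoxyphenyl)lithium | COc1c(Br)ccc(F)c1[Li]
F6 | step 4 | methyl 3-bromo-6-fluoro-2-methoxybenzoate | COC(=O)c1c(F)ccc(Br)c1OC
F7 | step 4 | 3-methylbutyl 2,2,4,4-tetramethyl-1,3-oxazolidine-3-carboxylate | CC(C)CCOC(=O)N1C(C)(C)COC1(C)C
F8 | step 4 | (R)-1-lithio-3-methylbutyl 2,2,4,4-tetramethyl-1,3-oxazolidine-3-carboxylate | [Li][C@@H](OC(=O)N1C(C)(C)COC1(C)C)CC(C)C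
F9 | step 4 | (R)-[3-methyl-1-(2,2,4,4-tetramethyl-1,3-oxazolidine-3-carbonyloxy)butyl]zinc chloride | Cl[Zn][C@@H](OC(=O)N1C(C)(C)COC1(C)C)CC(C)C
F10 | step 4 | methyl 6-fluoro-2-methoxy-3-[(1S)-3-methyl-1-(2,2,4,4-tetramethyl-1,3-oxazolidine-3-carbonyloxy)butyl]benzoate | COC(=O)c1c(F)ccc([C@@H](OC(=O)N2C(C)(C)COC2(C)C)CC(C)C)c1OC
F11 | step 4 | methyl 6-fluoro-3-[(1S)-1-{[(1-hydroxy-2-methylpropan-2-yl)carbamoyl]oxy}-3-methylbutyl]-2-methoxybenzoate | COC(=O)c1c(F)ccc([C@@H](OC(=O)NC(C)(C)CO)CC(C)C)c1OC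
F12 | step 6 | methyl 6-[2,6-bis(hydroxymethyl)-4-methylphenoxy]-3-[(1S)-1-hydroxy-3-methylbutyl]-2-methoxybenzoate | COC(=O)c1c(Oc2c(CO)cc(C)cc2CO)ccc([C@@H](O)CC(C)C)c1OC
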